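**Strategy.** Ring C is cut at O1–C2, which leads back to an open, racemic triaryl allylic alcohol. The plan exploits the fact that C2–C3–C4 sits between three electron-rich arenes (C4 on rings A and D, C2 on ring B). It is a latent diarylallyl cation that the ring A phenol oxygen can reach only at C2. A chiral N-triflylphosphoramide ionises the C4 carbinol and steers the closure, so that one operation erases the racemic centre, builds ring C, sets C2 and leaves a C3=C4 alkene. Hydroboration anti to ring B then sets C3 and C4 in the all-trans array, and hydrogenolysis of five benzyl ethers ends the route.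

Key step: step 5

Numbering: flavan numbering (O1, C2, C3, C4, C4a to C8a) is used throughout, also for open-chain precursors. Ring A is the benzo ring, ring B the catechol at C2, ring C the pyran and ring D the 2,4-dioxygenated 3-methoxyphenyl at C4. The target is (2R,3S,4R): rings B and D are both trans to the 3-OH.

The enantiomer of the catalyst in step 5 is chosen to deliver the (S)-chromene 11. Both catalyst enantiomers are equally available.

Step 1
Reactants: 1 4'-benzyloxy-2'-hydroxyacetophenone; 2 3,4-bis(benzyloxy)benzaldehyde
Product: 3 (E)-1-[4-(benzyloxy)-2-hydroxyphenyl]-3-[3,4-bis(benzyloxy)phenyl]prop-2-en-1-one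
Conditions: KOH, EtOH, rt; then aq HCl
Reagents that add atoms: none
Why: Claisen–Schmidt condensation, in which the methyl ketone enolate adds to the non-enolisable aldehyde, E1cB dehydration gives the conjugated (E)-enone, and the strongly basic medium keeps the 2'-phenolate from closing to the flavanone.

Step 2
Reactants: 4 2-methoxyresorcinol
Product: 5 1,3-bis(benzyloxy)-2-methoxybenzene
Conditions: BnBr (2.2 equiv), K2CO3, DMF, 60 °C
Reagents that add atoms: benzyl bromide, BrCc1ccccc1
Why: Williamson ether synthesis on both phenols; benzyl is chosen so that all five protecting groups fall in one final hydrogenolysis and the ring D ortho oxygen cannot compete in the key closure.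

Step 3
Reactants: 5 1,3-bis(benzyloxy)-2-methoxybenzene
Product: 6 1,3-bis(benzyloxy)-4-bromo-2-methoxybenzene
Conditions: NBS (1.0 equiv), MeCN, 0 °C to rt
Reagents that add atoms: N-bromosuccinimide, O=C1CCC(=O)N1Br
Why: Electrophilic aromatic bromination at C4, which is ortho to one benzyloxy group and para to the other, whereas C5 is activated only by the central methoxy group that is twisted out of conjugation, as in the 4-selective bromination of 1,2,3-trialkoxybenzenes.

Step 4
Reactants: 6 1,3-bis(benzyloxy)-4-bromo-2-methoxybenzene; 3 the (E)-chalcone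
Product: 9 rac-(E)-1-[4-(benzyloxy)-2-hydroxyphenyl]-1-[2,4-bis(benzyloxy)-3-methoxyphenyl]-3-[3,4-bis(benzyloxy)phenyl]prop-2-en-1-ol, via aryllithium 7 (not isolated), via sodium phenolate 8 (not isolated)
Conditions: 6, n-BuLi (1.05 equiv), THF, −78 °C; separately 3, NaH (1.05 equiv), THF, 0 °C; 8 cannulated into 7, −78 to −40 °C; H2O quench; filtration through basic alumina
Reagents that add atoms: n-butyllithium, [Li]CCCC (lithium of 7 only); sodium hydride, [Na+].[H-] (sodium of 8 only)
Why: Bromine–lithium exchange followed by 1,2-addition of the hard aryllithium to the enone carbonyl; prior deprotonation with NaH spares one equivalent of 7, the (E)-alkene is untouched, and the carbinol centre is deliberately racemic because the next step erases it.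

Step 5
Reactants: 9 the racemic tertiary allylic alcohol
Product: 11 (2S)-7-(benzyloxy)-2-[3,4-bis(benzyloxy)phenyl]-4-[2,4-bis(benzyloxy)-3-methoxyphenyl]-2H-chromene, via allyl cation 10 (not isolated)
Conditions: 3,3'-bis(2,4,6-triisopropylphenyl)-BINOL N-triflylphosphoramide (10 mol%) of the handedness that delivers 11, 4 Å MS, toluene, −78 °C, dark
Reagents that add atoms: none
Why: The strong chiral acid protonates the triply activated C4 carbinol and water leaves, which gives the delocalised C2–C3–C4 allyl cation 10 (the O-protonated form of a vinyl ortho-quinone methide of ring A) as a contact ion pair with the chiral phosphoramide anion. The free ring A phenol, hydrogen-bonded to that anion, attacks the C2 terminus and hands its proton to the anion, so that O1–C2 forms and the acid is regenerated. This is the known Brønsted acid catalysed asymmetric intramolecular allylic substitution (SN1' type) of 2-(1-hydroxy-1,3-diarylallyl)phenols to 2,4-diaryl-2H-chromenes, applied here to a more oxygenated member of the class. Ring C closes in the 6-endo-trig mode, equivalent to an oxa-6π electrocyclisation of the quinone methide form. The only new stereocentre, C2, is controlled by the catalyst anion, which shields one face of the planar C2 terminus, and since ionisation erases the C4 centre of racemic 9, both enantiomers should converge on (S)-11. Site selectivity is secured by the substrate and conditions: attack at C4 would give a four-membered ring, the ring D ortho oxygen is blocked as a benzyl ether so that only the ring A oxygen can close, and low temperature in a non-polar solvent holds back Friedel–Crafts closure to indenes and re-ionisation of the product.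

Step 6
Reactants: 11 the (2S)-chromene
Product: 13 penta-O-benzyl ether of the target (2R and 3S; rings B and D both trans to the free 3-OH), via C3 alkylborane 12 (not isolated)
Conditions: BH3·THF, THF, 0 °C to rt; then H2O, NaOH (aq), H2O2, 0 °C
Reagents that add atoms: hydrogen peroxide, OO (oxygen of the 3-OH); borane–THF, [BH3-][O+]1CCCC1 (boron of 12 only)
Why: Hydroboration–oxidation as known for flav-3-enes; boron goes to the less substituted C3 and hydride to the diaryl-substituted C4 in a concerted syn addition on the face anti to ring B, and oxidation with retention places the 3-OH trans to ring B (sets C3) and cis to H4, hence trans to ring D (sets C4).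

Step 7
Reactants: 13 the penta-O-benzyl ether
Product: 14 (2R,3S,4R)-2-(3,4-dihydroxyphenyl)-4-(2,4-dihydroxy-3-methoxyphenyl)chromane-3,7-diol
Conditions: H2 (1 atm), Pd(OH)2/C, THF/MeOH, rt; filtration and concentration under argon
Reagents that add atoms: none
Why: Catalytic hydrogenolysis of the five aryl benzyl ethers, standard for perbenzylated flavan-3-ols; the cyclic C2–O1 bond, the methyl ether and the three stereocentres should not be affected under these mild neutral conditions.

**Compound list**

1 | 4'-benzyloxy-2'-hydroxyacetophenone | CC(=O)c1ccc(OCc2ccccc2)cc1O | starting material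
2 | 3,4-bis(benzyloxy)benzaldehyde | O=Cc1ccc(OCc2ccccc2)c(OCc2ccccc2)c1 | starting material
3 | (E)-1-[4-(benzyloxy)-2-hydroxyphenyl]-3-[3,4-bis(benzyloxy)phenyl]prop-2-en-1-one | O=C(/C=C/c1ccc(OCc2ccccc2)c(OCc2ccccc2)c1)c1ccc(OCc2ccccc2)cc1O | intermediate
4 | 2-methoxyresorcinol (2-methoxybenzene-1,3-diol) | COc1c(O)cccc1O | starting material
5 | 1,3-bis(benzyloxy)-2-methoxybenzene | COc1c(OCc2ccccc2)cccc1OCc1ccccc1 | intermediate
6 | 1,3-bis(benzyloxy)-4-bromo-2-methoxybenzene | COc1c(OCc2ccccc2)ccc(Br)c1OCc1ccccc1 | intermediate
7 | [2,4-bis(benzyloxy)-3-methoxyphenyl]lithium | COc1c(OCc2ccccc2)ccc([Li])c1OCc1ccccc1 | intermediate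
8 | sodium 2'-phenolate of chalcone 3 | [Na+].[O-]c1cc(OCc2ccccc2)ccc1C(=O)/C=C/c1ccc(OCc2ccccc2)c(OCc2ccccc2)c1 | intermediate
9 | racemic (E)-triaryl tertiary allylic alcohol with free ring A phenol | OC(/C=C/c1ccc(OCc2ccccc2)c(OCc2ccccc2)c1)(c1ccc(OCc2ccccc2)cc1O)c1ccc(OCc2ccccc2)c(OC)c1OCc1ccccc1 | intermediate
10 | C2–C3–C4 triarylallyl cation (ion pair with the catalyst anion) | Oc1cc(OCc2ccccc2)ccc1[C+](/C=C/c1ccc(OCc2ccccc2)c(OCc2ccccc2)c1)c1ccc(OCc2ccccc2)c(OC)c1OCc1ccccc1 | intermediate
11 | (2S)-2,4-diaryl-2H-chromene, pentabenzyl protected | COc1c(OCc2ccccc2)ccc(C2=C[C@@H](c3ccc(OCc4ccccc4)c(OCc4ccccc4)c3)Oc3cc(OCc4ccccc4)ccc23)c1OCc1ccccc1 | intermediate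
12 | C3 alkylborane (BH2 trans to rings B and D) | COc1c(OCc2ccccc2)ccc([C@@H]2c3ccc(OCc4ccccc4)cc3O[C@H](c3ccc(OCc4ccccc4)c(OCc4ccccc4)c3)[C@H]2B)c1OCc1ccccc1 | intermediate
13 | penta-O-benzyl ether of the target, 2,3-trans-3,4-trans | COc1c(OCc2ccccc2)ccc([C@@H]2c3ccc(OCc4ccccc4)cc3O[C@H](c3ccc(OCc4ccccc4)c(OCc4ccccc4)c3)[C@H]2O)c1OCc1ccccc1 | intermediate
14 | (2R,3S,4R)-2-(3,4-dihydroxyphenyl)-4-(2,4-dihydroxy-3-methoxyphenyl)chromane-3,7-diol | COc1c(O)ccc([C@@H]2c3ccc(O)cc3O[C@H](c3ccc(O)c(O)c3)[C@H]2O)c1O | target

**Step count.** The route has 7 steps in total. The longest linear sequence is 6 steps (4 → 5 → 6 → 9 → 11 → 13 → 14).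

**Steps most likely to fail**

1. **Step 5.** Enantiomeric purity may be lost. The cation is so well stabilised by three oxygenated rings that the ion pair can loosen, an uncatalysed background closure can set in, and the product can re-ionise at C2–O1. The fallback replaces asymmetric catalysis by resolution.
   - It sets out from 9, which is closed with an achiral acid (pyridinium p-toluenesulfonate, CH2Cl2, 0 °C) to the racemic chromene F1.
   - Preparative chromatography on a chiral stationary phase (amylose carbamate phase, supercritical CO2/MeOH) separates this into 11, where the route is rejoined, and the (2R)-chromene F2.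
   - F2 is returned to F1 by the same achiral acid and recycled.

2. **Step 6.** Addition to the hindered trisubstituted alkene may be slow. The ring may open by β-elimination of the ring A aryloxide from the β-boryl ether, or the facial selectivity may be insufficient.

3. **Step 4.** Addition to the electron-rich, phenolate-conjugated ketone may be sluggish. Conjugate addition may compete, and the very labile alcohol may ionise and close racemically during work-up. The fallback masks the nucleophile of the key step until it is needed.
   - It sets out from 3, which TBSCl and imidazole in DMF convert into the 2'-O-TBS chalcone F3, a more electrophilic ketone.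
   - Addition of 7 at −78 °C gives the O-TBS tertiary alcohol F4, which cannot close.
   - Bu4NF in THF at 0 °C (basic, non-ionising) releases 9 just before the key step, where the route is rejoined.

**Further compounds**

F1 | step 5 | racemic 2,4-diaryl-2H-chromene, pentabenzyl protected | COc1c(OCc2ccccc2)ccc(C2=CC(c3ccc(OCc4ccccc4)c(OCc4ccccc4)c3)Oc3cc(OCc4ccccc4)ccc23)c1OCc1ccccc1
F2 | step 5 | (2R)-2,4-diaryl-2H-chromene, enantiomer of 11 | COc1c(OCc2ccccc2)ccc(C2=C[C@H](c3ccc(OCc4ccccc4)c(OCc4ccccc4)c3)Oc3cc(OCc4ccccc4)ccc23)c1OCc1ccccc1
F3 | step 4 | 2'-O-TBS ether of chalcone 3 | CC(C)(C)[Si](C)(C)Oc1cc(OCc2ccccc2)ccc1C(=O)/C=C/c1ccc(OCc2ccccc2)c(OCc2ccccc2)c1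
F4 | step 4 | racemic O-TBS ether (ring A phenol) of alcohol 9 | CC(C)(C)[Si](C)(C)Oc1cc(OCc2ccccc2)ccc1C(O)(/C=C/c1ccc(OCc2ccccc2)c(OCc2ccccc2)c1)c1ccc(OCc2ccccc2)c(OC)c1OCc1ccccc1
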